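The route rests on cutting the side-chain acyl carbon away from both its Cα and the oxygen on C3 of ring B (the dihydrofuran; ring A is the arene). The key step exploits the free benzylic C3 hydroxyl, whose C3–O bond must never become a leaving group because O1 and the C6 oxygen on ring A make C3 ionisable, together with the Cα–I bond of a Z-iodoalkene that stores the fragile alkene geometry. Palladium inserts CO between the two, forming the acyl–Cα and acyl–O bonds in one operation without any activated acid. The precursor is the cis-(2S,3S) C3 alcohol bearing C2 isopropenyl, C5 acetyl and a TIPS ether on the C6 oxygen.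

Key step: step 12

Assumption: compound 1 is taken as a catalogue chemical, and the (R,R) ligand in step 4 is assigned from the aryl ketone model of the Ru–TsDPEN catalyst (the (S,S) ligand would be used if the sense proved opposite).

Step 1
Reactants: 1 methyl 5-bromo-2,4-dihydroxybenzoate
Product: 2 methyl 5-bromo-2-hydroxy-4-(triisopropylsilyloxy)benzoate
Conditions: TIPSCl (1.1 equiv), imidazole, DMF, 0 °C to rt
Reagents that add atoms: triisopropylsilyl chloride CC(C)[Si](Cl)(C(C)C)C(C)C
Why: Chemoselective silyl ether formation, in which the free and more acidic 4-hydroxyl should be silylated while the 2-hydroxyl stays locked in its hydrogen bond to the ester carbonyl.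

Step 2
Reactants: 2 methyl 5-bromo-2-hydroxy-4-(triisopropylsilyloxy)benzoate; 3 methyl bromoacetate
Product: 4 methyl 5-bromo-2-(2-methoxy-2-oxoethoxy)-4-(triisopropylsilyloxy)benzoate
Conditions: 3 (1.3 equiv), K2CO3, acetone, reflux
Reagents that add atoms: none
Why: Williamson ether synthesis, in which the salicylate phenoxide should displace bromide from the activated primary halide while dry K2CO3 in acetone leaves the bulky, bromine-flanked aryl TIPS ether untouched.

Step 3
Reactants: 4 methyl 5-bromo-2-(2-methoxy-2-oxoethoxy)-4-(triisopropylsilyloxy)benzoate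
Product: 5 methyl 5-bromo-3-oxo-6-(triisopropylsilyloxy)-2,3-dihydrobenzofuran-2-carboxylate
Conditions: LiN(SiMe3)2 (2.2 equiv), THF, −78 to 0 °C; aq. NH4Cl
Reagents that add atoms: none
Why: Dieckmann condensation, in which the aryloxyacetate enolate should attack the ortho benzoate carbonyl in a 5-exo acyl substitution driven by formation of the product enolate, the non-nucleophilic amide base at low temperature sparing the silyl ether (the product rests largely as its aromatic enol, so C2 is configurationally labile).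

Step 4
Reactants: 5 methyl 5-bromo-3-oxo-6-(triisopropylsilyloxy)-2,3-dihydrobenzofuran-2-carboxylate
Product: 6 methyl (2R,3S)-5-bromo-3-hydroxy-6-(triisopropylsilyloxy)-2,3-dihydrobenzofuran-2-carboxylate
Conditions: RuCl(p-cymene)[(R,R)-TsDPEN] (2 mol %), HCO2H/Et3N (5:2), CH2Cl2, 30 °C
Reagents that add atoms: none
Why: Noyori-type asymmetric transfer hydrogenation with dynamic kinetic resolution, in which C2 epimerises rapidly through the enol while the chiral Ru hydride reduces only the keto enantiomer that lets hydride arrive anti to the ester, so that C3 (S, catalyst control with ring A as the aryl group) and C2 (R, cis to the new hydroxyl) should be set together.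

Step 5
Reactants: 6 methyl (2R,3S)-5-bromo-3-hydroxy-6-(triisopropylsilyloxy)-2,3-dihydrobenzofuran-2-carboxylate
Product: 8 (2R,3S)-5-bromo-2-(2-hydroxypropan-2-yl)-6-(triisopropylsilyloxy)-2,3-dihydrobenzofuran-3-ol, via methyl ketone 7 (not isolated)
Conditions: MeMgBr (4 equiv), THF, −20 to 0 °C; aq. NH4Cl
Reagents that add atoms: methylmagnesium bromide C[Mg]Br
Why: Double Grignard addition to an ester, in which the first equivalent forms the C3 magnesium alkoxide (a non-leaving group that blocks β-elimination to the benzofuran) and two more convert the ester through ketone 7 into the tertiary carbinol without touching C2, C3, the aryl bromide or the TIPS ether.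

Step 6
Reactants: 8 (2R,3S)-5-bromo-2-(2-hydroxypropan-2-yl)-6-(triisopropylsilyloxy)-2,3-dihydrobenzofuran-3-ol
Product: 9 2-[(2R,3S)-5-bromo-3-(triethylsilyloxy)-6-(triisopropylsilyloxy)-2,3-dihydrobenzofuran-2-yl]propan-2-ol
Conditions: Et3SiCl (1.1 equiv), imidazole, CH2Cl2, 0 °C
Reagents that add atoms: chlorotriethylsilane CC[Si](Cl)(CC)CC
Why: Selective silylation, in which Et3SiCl with imidazole should cap the secondary C3 hydroxyl and leave the tertiary carbinol free, so that the ionisable benzylic alcohol is masked before the dehydration.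

Step 7
Reactants: 9 2-[(2R,3S)-5-bromo-3-(triethylsilyloxy)-6-(triisopropylsilyloxy)-2,3-dihydrobenzofuran-2-yl]propan-2-ol
Product: 10 (2S,3S)-5-bromo-2-isopropenyl-3-(triethylsilyloxy)-6-(triisopropylsilyloxy)-2,3-dihydrobenzofuran
Conditions: Burgess reagent (MeO2CN−SO2N+Et3), toluene, 50 °C
Reagents that add atoms: none
Why: Burgess dehydration by syn elimination through the tertiary sulfamate, in which loss of one of six methyl hydrogens in preference to the single oxygen-deactivated C2 hydrogen should give the isopropenyl group (the C2 descriptor changes to S by priority only).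

Step 8
Reactants: 10 (2S,3S)-5-bromo-2-isopropenyl-3-(triethylsilyloxy)-6-(triisopropylsilyloxy)-2,3-dihydrobenzofuran
Product: 13 cis-(2S,3S)-5-acetyl-3-hydroxy-2-isopropenyl-6-(triisopropylsilyloxy)-2,3-dihydrobenzofuran, via enol ether 11 (not isolated), via silylated ketone 12 (not isolated)
Conditions: Bu3SnC(OEt)=CH2 (1.5 equiv), Pd(PPh3)4 (5 mol %), toluene, 100 °C; then 1 M HCl, THF, 0 °C to rt
Reagents that add atoms: tributyl(1-ethoxyvinyl)stannane CCCC[Sn](CCCC)(CCCC)C(=C)OCC; water O
Why: Stille coupling followed by acid hydrolysis, in which the alkenylstannane should replace the C5 bromine and brief dilute acid should then unmask the methyl ketone and cleave the acid-labile secondary TES ether, the aryl TIPS ether being acid-stable and the acetylated ring A resisting ionisation at C3.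

Step 9
Reactants: 14 crotonaldehyde
Product: 15 (Z)-2-iodobut-2-enal
Conditions: I2 (1.5 equiv), K2CO3, DMAP (20 mol %), THF/H2O (1:1), rt
Reagents that add atoms: iodine II
Why: α-Iodination of an enal by a Morita–Baylis–Hillman-type addition, iodination and elimination sequence, in which E1cB loss of DMAP should return the thermodynamically preferred Z isomer with the aldehyde trans to the methyl group.

Step 10
Reactants: 15 (Z)-2-iodobut-2-enal
Product: 16 (Z)-2-iodobut-2-en-1-ol
Conditions: NaBH4, CeCl3·7H2O, MeOH, 0 °C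
Reagents that add atoms: none
Why: Luche reduction, in which CeCl3-modified NaBH4 should reduce the aldehyde in the 1,2 sense without touching the C–I bond or the alkene geometry.

Step 11
Reactants: 16 (Z)-2-iodobut-2-en-1-ol
Product: 17 (Z)-2-iodobut-2-enyl acetate
Conditions: Ac2O, Et3N, DMAP (cat.), CH2Cl2, 0 °C
Reagents that add atoms: acetic anhydride CC(=O)OC(C)=O
Why: Acylation of a primary alcohol, for which DMAP catalysis is safe at this stage because the iodoalkene carries no conjugated acceptor open to SN2′ attack.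

Step 12
Reactants: 13 cis-(2S,3S)-5-acetyl-3-hydroxy-2-isopropenyl-6-(triisopropylsilyloxy)-2,3-dihydrobenzofuran; 17 (Z)-2-iodobut-2-enyl acetate; 18 carbon monoxide
Product: 19 (2S,3S)-5-acetyl-2-isopropenyl-6-(triisopropylsilyloxy)-2,3-dihydrobenzofuran-3-yl (Z)-2-(acetoxymethyl)but-2-enoate
Conditions: 17 (2 equiv), Pd(OAc)2 (5 mol %), Xantphos (5.5 mol %), i-Pr2NEt (3 equiv), CO (1 atm), 4 Å MS, toluene, 70 °C
Reagents that add atoms: none
Why: The Cα–I bond of 17 should add oxidatively, with retention, to zerovalent palladium (formed in the flask from Pd(OAc)2 and Xantphos), CO should insert to give a (Z)-alkenoyl palladium iodide, and the C3 hydroxyl of 13, assisted by i-Pr2NEt, should attack the acyl ligand to release ester 19 and regenerate the catalyst. The closest known reaction type is the Heck alkoxycarbonylation of alkenyl iodides with secondary alcohols at atmospheric CO pressure. No ring is closed and no stereocentre is created: C2 and C3 are untouched because the C3–O bond is never broken, and the Z geometry is inherited from 17. Chemoselectivity for the C3 hydroxyl is secured by the TIPS ether on the C6 oxygen, and the absence of any free acyl electrophile or nucleophilic acylation catalyst closes the paths to Z to E isomerisation and SN2′ loss of acetate. Insertion into C–I is expected to outrun ionisation of the allylic acetate under CO, helped by the excess of 17 and by a ligand to palladium ratio near one that leaves little free phosphine.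

Step 13
Reactants: 19 (2S,3S)-5-acetyl-2-isopropenyl-6-(triisopropylsilyloxy)-2,3-dihydrobenzofuran-3-yl (Z)-2-(acetoxymethyl)but-2-enoate
Product: 20 (2S,3S)-5-acetyl-6-hydroxy-2-isopropenyl-2,3-dihydrobenzofuran-3-yl (Z)-2-(acetoxymethyl)but-2-enoate
Conditions: HF·pyridine, pyridine, THF, 0 °C
Reagents that add atoms: none
Why: Fluoride-mediated cleavage of an aryl silyl ether, which should be fast at 0 °C because the ortho acetyl group stabilises the departing phenoxide, while the buffered non-basic medium keeps the C6 phenol protonated so that it cannot expel the C3 ester as a quinone methide or disturb the allylic acetate.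

Compound list
1 | methyl 5-bromo-2,4-dihydroxybenzoate | COC(=O)c1cc(Br)c(O)cc1O | starting material
2 | methyl 5-bromo-2-hydroxy-4-(triisopropylsilyloxy)benzoate | COC(=O)c1cc(Br)c(O[Si](C(C)C)(C(C)C)C(C)C)cc1O | intermediate
3 | methyl bromoacetate | COC(=O)CBr | starting material
4 | methyl 5-bromo-2-(2-methoxy-2-oxoethoxy)-4-(triisopropylsilyloxy)benzoate | COC(=O)COc1cc(O[Si](C(C)C)(C(C)C)C(C)C)c(Br)cc1C(=O)OC | intermediate
5 | methyl 5-bromo-3-oxo-6-(triisopropylsilyloxy)-2,3-dihydrobenzofuran-2-carboxylate (racemic at C2; in equilibrium with its 3-hydroxybenzofuran enol) | COC(=O)C1Oc2cc(O[Si](C(C)C)(C(C)C)C(C)C)c(Br)cc2C1=O | intermediate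
6 | methyl (2R,3S)-5-bromo-3-hydroxy-6-(triisopropylsilyloxy)-2,3-dihydrobenzofuran-2-carboxylate (cis) | COC(=O)[C@@H]1Oc2cc(O[Si](C(C)C)(C(C)C)C(C)C)c(Br)cc2[C@@H]1O | intermediate
7 | 1-[(2R,3S)-5-bromo-3-hydroxy-6-(triisopropylsilyloxy)-2,3-dihydrobenzofuran-2-yl]ethanone (formed in the flask as its magnesium alkoxide) | CC(=O)[C@@H]1Oc2cc(O[Si](C(C)C)(C(C)C)C(C)C)c(Br)cc2[C@@H]1O | intermediate
8 | (2R,3S)-5-bromo-2-(2-hydroxypropan-2-yl)-6-(triisopropylsilyloxy)-2,3-dihydrobenzofuran-3-ol | CC(C)(O)[C@@H]1Oc2cc(O[Si](C(C)C)(C(C)C)C(C)C)c(Br)cc2[C@@H]1O | intermediate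
9 | 2-[(2R,3S)-5-bromo-3-(triethylsilyloxy)-6-(triisopropylsilyloxy)-2,3-dihydrobenzofuran-2-yl]propan-2-ol | CC(C)(O)[C@@H]1Oc2cc(O[Si](C(C)C)(C(C)C)C(C)C)c(Br)cc2[C@@H]1O[Si](CC)(CC)CC | intermediate
10 | (2S,3S)-5-bromo-2-isopropenyl-3-(triethylsilyloxy)-6-(triisopropylsilyloxy)-2,3-dihydrobenzofuran | C=C(C)[C@@H]1Oc2cc(O[Si](C(C)C)(C(C)C)C(C)C)c(Br)cc2[C@@H]1O[Si](CC)(CC)CC | intermediate
11 | (2S,3S)-5-(1-ethoxyvinyl)-2-isopropenyl-3-(triethylsilyloxy)-6-(triisopropylsilyloxy)-2,3-dihydrobenzofuran (formed in the flask) | C=C(C)[C@@H]1Oc2cc(O[Si](C(C)C)(C(C)C)C(C)C)c(C(=C)OCC)cc2[C@@H]1O[Si](CC)(CC)CC | intermediate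
12 | 1-[(2S,3S)-2-isopropenyl-3-(triethylsilyloxy)-6-(triisopropylsilyloxy)-2,3-dihydrobenzofuran-5-yl]ethanone (formed in the flask) | C=C(C)[C@@H]1Oc2cc(O[Si](C(C)C)(C(C)C)C(C)C)c(C(C)=O)cc2[C@@H]1O[Si](CC)(CC)CC | intermediate
13 | cis-(2S,3S)-5-acetyl-3-hydroxy-2-isopropenyl-6-(triisopropylsilyloxy)-2,3-dihydrobenzofuran | C=C(C)[C@@H]1Oc2cc(O[Si](C(C)C)(C(C)C)C(C)C)c(C(C)=O)cc2[C@@H]1O | intermediate
14 | crotonaldehyde, (E)-but-2-enal | C/C=C/C=O | starting material
15 | (Z)-2-iodobut-2-enal | C/C=C(\I)C=O | intermediate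
16 | (Z)-2-iodobut-2-en-1-ol | C/C=C(\I)CO | intermediate
17 | (Z)-2-iodobut-2-enyl acetate | C/C=C(\I)COC(C)=O | intermediate
18 | carbon monoxide | [C-]#[O+] | starting material
19 | (2S,3S)-5-acetyl-2-isopropenyl-6-(triisopropylsilyloxy)-2,3-dihydrobenzofuran-3-yl (Z)-2-(acetoxymethyl)but-2-enoate | C=C(C)[C@@H]1Oc2cc(O[Si](C(C)C)(C(C)C)C(C)C)c(C(C)=O)cc2[C@@H]1OC(=O)/C(=C\C)COC(C)=O | intermediate
20 | (2S,3S)-5-acetyl-6-hydroxy-2-isopropenyl-2,3-dihydrobenzofuran-3-yl (Z)-2-(acetoxymethyl)but-2-enoate (CNP0193314.1) | C=C(C)[C@@H]1Oc2cc(O)c(C(C)=O)cc2[C@@H]1OC(=O)/C(=C\C)COC(C)=O | target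

Total step count: 13 (steps 1 to 8 for the alcohol, steps 9 to 11 for the iodide, steps 12 and 13 for union and release).
Longest linear sequence: 10 steps (steps 1 to 8, then 12 and 13).

Steps most likely to fail

Step 12. Zerovalent palladium may ionise the allylic acetate of 17 or of product 19, or the alkenylpalladium may lose acetate by β-elimination, faster than the hindered C3 hydroxyl captures the acylpalladium. The result would be erosion of the Z geometry, scrambling of the acetoxymethyl group or a stalled esterification. The fallback fixes the alkene geometry in an isolable acid that has no allylic leaving group and transfers the acyl group by a mixed anhydride. It sets out from 16 and 13 and comes back at 19. Silylation of 16 (TBSCl, imidazole, DMF) would give (Z)-tert-butyl[(2-iodobut-2-enyl)oxy]dimethylsilane F1. Hydroxycarbonylation (Pd(OAc)2, PPh3, CO, K2CO3, DMF/H2O), in which water is an unhindered nucleophile, would give (Z)-2-[(tert-butyldimethylsilyloxy)methyl]but-2-enoic acid F2. Treatment with 2,4,6-trichlorobenzoyl chloride and Et3N in toluene would form the Yamaguchi mixed anhydride F3. Heated with 13 at 80 °C without a nucleophilic catalyst, F3 should deliver the silyloxymethyl ester (2S,3S)-5-acetyl-2-isopropenyl-6-(triisopropylsilyloxy)-2,3-dihydrobenzofuran-3-yl (Z)-2-[(tert-butyldimethylsilyloxy)methyl]but-2-enoate F4. Camphorsulfonic acid (cat.) in MeOH/CH2Cl2 at 0 °C should cleave only the primary alkyl silyl ether to give the (Z)-2-(hydroxymethyl)but-2-enoate F5. Ac2O in pyridine would then return 19.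

Step 4. The β-keto ester rests as its aromatic enol, so hydride transfer may be slow, and facial or cis selectivity may be poor. The fallback replaces asymmetric catalysis by substrate-controlled reduction and enzymatic resolution. It sets out from 5 and comes back at 6. NaBH4 in MeOH at −40 °C, with hydride arriving anti to the ester, should give the racemic cis hydroxy ester F6. Candida antarctica lipase B with vinyl acetate in MTBE is predicted by Kazlauskas' rule (ring A as the large group) to acetylate the (3S) enantiomer, giving methyl (2R,3S)-3-acetoxy-5-bromo-6-(triisopropylsilyloxy)-2,3-dihydrobenzofuran-2-carboxylate F7. F7 would be separated from the unreacted methyl (2S,3R)-5-bromo-3-hydroxy-6-(triisopropylsilyloxy)-2,3-dihydrobenzofuran-2-carboxylate F8. Neutral butanolysis of F7 with the same lipase (n-BuOH, MTBE) avoids base-induced elimination to the benzofuran and would return 6.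

Step 7. Elimination may run toward the C2–H bond to give the exocyclic enol ether, or the tertiary sulfamate may ionise with participation of O1 and rearrange. The fallback builds the alkene by carbonyl methylenation, where the regiochemistry is unambiguous. It sets out from 6 and comes back at 10. Et3SiCl and imidazole would give methyl (2R,3S)-5-bromo-3-(triethylsilyloxy)-6-(triisopropylsilyloxy)-2,3-dihydrobenzofuran-2-carboxylate F9. MeNH(OMe)·HCl with i-PrMgCl in THF at −20 °C would give the Weinreb amide F10. MeMgBr would give the methyl ketone 1-[(2R,3S)-5-bromo-3-(triethylsilyloxy)-6-(triisopropylsilyloxy)-2,3-dihydrobenzofuran-2-yl]ethanone F11. The non-basic reagent Cp2Ti(μ-CH2)(μ-Cl)AlMe2 (Tebbe methylenation, THF, −40 to 0 °C) should then give 10 without epimerising C2.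

Further compounds
F1 | step 12 | (Z)-tert-butyl[(2-iodobut-2-enyl)oxy]dimethylsilane | C/C=C(\I)CO[Si](C)(C)C(C)(C)C
F2 | step 12 | (Z)-2-[(tert-butyldimethylsilyloxy)methyl]but-2-enoic acid | C/C=C(\C(=O)O)CO[Si](C)(C)C(C)(C)C
F3 | step 12 | (Z)-2-[(tert-butyldimethylsilyloxy)methyl]but-2-enoic 2,4,6-trichlorobenzoic anhydride | C/C=C(\C(=O)OC(=O)c1c(Cl)cc(Cl)cc1Cl)CO[Si](C)(C)C(C)(C)C
F4 | step 12 | (2S,3S)-5-acetyl-2-isopropenyl-6-(triisopropylsilyloxy)-2,3-dihydrobenzofuran-3-yl (Z)-2-[(tert-butyldimethylsilyloxy)methyl]but-2-enoate | C=C(C)[C@@H]1Oc2cc(O[Si](C(C)C)(C(C)C)C(C)C)c(C(C)=O)cc2[C@@H]1OC(=O)/C(=C\C)CO[Si](C)(C)C(C)(C)C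
F5 | step 12 | (2S,3S)-5-acetyl-2-isopropenyl-6-(triisopropylsilyloxy)-2,3-dihydrobenzofuran-3-yl (Z)-2-(hydroxymethyl)but-2-enoate | C=C(C)[C@@H]1Oc2cc(O[Si](C(C)C)(C(C)C)C(C)C)c(C(C)=O)cc2[C@@H]1OC(=O)/C(=C\C)CO
F6 | step 4 | racemic cis methyl 5-bromo-3-hydroxy-6-(triisopropylsilyloxy)-2,3-dihydrobenzofuran-2-carboxylate, (2R,3S) and (2S,3R) in equal amounts | COC(=O)[C@@H]1Oc2cc(O[Si](C(C)C)(C(C)C)C(C)C)c(Br)cc2[C@@H]1O.COC(=O)[C@H]1Oc2cc(O[Si](C(C)C)(C(C)C)C(C)C)c(Br)cc2[C@H]1O
F7 | step 4 | methyl (2R,3S)-3-acetoxy-5-bromo-6-(triisopropylsilyloxy)-2,3-dihydrobenzofuran-2-carboxylate | COC(=O)[C@@H]1Oc2cc(O[Si](C(C)C)(C(C)C)C(C)C)c(Br)cc2[C@@H]1OC(C)=O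
F8 | step 4 | methyl (2S,3R)-5-bromo-3-hydroxy-6-(triisopropylsilyloxy)-2,3-dihydrobenzofuran-2-carboxylate | COC(=O)[C@H]1Oc2cc(O[Si](C(C)C)(C(C)C)C(C)C)c(Br)cc2[C@H]1O
F9 | step 7 | methyl (2R,3S)-5-bromo-3-(triethylsilyloxy)-6-(triisopropylsilyloxy)-2,3-dihydrobenzofuran-2-carboxylate | COC(=O)[C@@H]1Oc2cc(O[Si](C(C)C)(C(C)C)C(C)C)c(Br)cc2[C@@H]1O[Si](CC)(CC)CC
F10 | step 7 | (2R,3S)-5-bromo-N-methoxy-N-methyl-3-(triethylsilyloxy)-6-(triisopropylsilyloxy)-2,3-dihydrobenzofuran-2-carboxamide | CON(C)C(=O)[C@@H]1Oc2cc(O[Si](C(C)C)(C(C)C)C(C)C)c(Br)cc2[C@@H]1O[Si](CC)(CC)CC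
F11 | step 7 | 1-[(2R,3S)-5-bromo-3-(triethylsilyloxy)-6-(triisopropylsilyloxy)-2,3-dihydrobenzofuran-2-yl]ethanone | CC(=O)[C@@H]1Oc2cc(O[Si](C(C)C)(C(C)C)C(C)C)c(Br)cc2[C@@H]1O[Si](CC)(CC)CC
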